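**Strategy.** Ring A is a 2-acylcyclohexane-1,3,5-trione whose spiro carbon C1 (C5' of the trans-hydrindane) carries both flanking carbonyls C2 and C6, i.e. a disubstituted malonyl unit. The route hinges on a [3+3] union of hydrindane gem-diester 12 with the dianion of 6-methylheptane-2,4-dione: crossed Claisen acylation of the exposed equatorial ester, then Dieckmann closure of the C2–C3 bond onto the shielded axial ester. This builds ring A and fixes the spiro centre in one operation. Diester 12 comes from (R)-limonene oxide (source of C7a') by ring contraction, malonate annulation and face-selective hydration; gem-diprenylation at C5 ends the synthesis.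

Key step: step 9

Remark: the enolised tricarbonyl ring is written in the tautomer of the target structure throughout; bicyclic intermediates are numbered as octahydroindenes with C3 and C7 the carbinol carbons, C3a and C7a the ring-fusion carbons and C5 the quaternary (later spiro) carbon.

Step 1
Reactants: 1 (+)-limonene 1,2-oxide, (4R)-1-methyl-4-(prop-1-en-2-yl)-7-oxabicyclo[4.1.0]heptane, commercial cis/trans mixture
Product: 2 (3R)-6-oxo-3-(prop-1-en-2-yl)heptanal
Conditions: H5IO6, THF/H2O, 0 °C to rt
Reagents that add atoms: water, O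
Why: Acid-mediated hydrolysis of both epoxide diastereomers to the 1,2-diol and periodate glycol cleavage (Malaprade reaction) open the ring to the keto aldehyde without touching the isopropenyl group or the C3 stereocentre.

Step 2
Reactants: 2 (3R)-6-oxo-3-(prop-1-en-2-yl)heptanal
Product: 3 (5S)-2-methyl-5-(prop-1-en-2-yl)cyclopent-1-ene-1-carbaldehyde
Conditions: piperidine (cat.), AcOH (cat.), benzene, reflux, Dean–Stark
Reagents that add atoms: none
Why: The enamine of the aldehyde adds to the methyl ketone (5-enolexo intramolecular aldol) and the adduct dehydrates to the conjugated enal (aldol condensation), the C5 stereocentre being non-enolisable.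

Step 3
Reactants: 3 (5S)-2-methyl-5-(prop-1-en-2-yl)cyclopent-1-ene-1-carbaldehyde
Product: 4 (1S,2S,5R)-5-methyl-2-(prop-1-en-2-yl)-6-oxabicyclo[3.1.0]hexane-1-carbaldehyde
Conditions: 30% aq. H2O2, NaOH (cat.), MeOH, 0 °C
Reagents that add atoms: hydrogen peroxide, OO
Why: Weitz–Scheffer nucleophilic epoxidation touches only the electron-poor enal double bond, and ring closure of the hydroperoxide adduct should occur on the face anti to the adjacent C2 isopropenyl group, which sets C1 and C5 together.

Step 4
Reactants: 4 (1S,2S,5R)-5-methyl-2-(prop-1-en-2-yl)-6-oxabicyclo[3.1.0]hexane-1-carbaldehyde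
Product: 6 (1R,2R,3R)-2-(hydroxymethyl)-1-methyl-3-(prop-1-en-2-yl)cyclopentan-1-ol, via hydroxy aldehyde 5 (not isolated)
Conditions: SmI2 (2.2 equiv), MeOH, THF, −90 °C; aqueous work-up; crude in CH2Cl2, DBU (cat.), 0 °C; then MeOH, NaBH4, 0 °C
Reagents that add atoms: none
Why: Reductive cleavage of the Cα–O bond of the α,β-epoxy carbonyl unit by SmI2 gives the β-hydroxy aldehyde 5 with the carbinol configuration retained, brief base equilibration of the enolisable C1 should place the formyl group trans to both flanking carbon substituents (cis to the hydroxyl), and NaBH4 fixes this as the 1,3-diol.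

Step 5
Reactants: 6 (1R,2R,3R)-2-(hydroxymethyl)-1-methyl-3-(prop-1-en-2-yl)cyclopentan-1-ol
Product: 7 [(1R,2R,5R)-2-hydroxy-2-methyl-5-(prop-1-en-2-yl)cyclopentyl]methyl 4-methylbenzenesulfonate
Conditions: TsCl (1.1 equiv), Et3N, DMAP (cat.), CH2Cl2, 0 °C
Reagents that add atoms: 4-toluenesulfonyl chloride, Cc1ccc(cc1)S(Cl)(=O)=O
Why: Sulfonylation discriminates the primary from the tertiary hydroxyl on steric grounds.

Step 6
Reactants: 7 [(1R,2R,5R)-2-hydroxy-2-methyl-5-(prop-1-en-2-yl)cyclopentyl]methyl 4-methylbenzenesulfonate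
Product: 8 [(1R,2R,5R)-5-(3-chloroprop-1-en-2-yl)-2-hydroxy-2-methylcyclopentyl]methyl 4-methylbenzenesulfonate
Conditions: Ca(OCl)2, solid CO2, CH2Cl2/H2O, 0 °C
Reagents that add atoms: calcium hypochlorite, [Ca+2].[O-]Cl.[O-]Cl
Why: Ene-type allylic chlorination of the 1,1-disubstituted alkene by HOCl formed in the flask gives the 2-(chloromethyl)allyl unit with double-bond shift, while the tosylate and the tertiary alcohol are inert.

Step 7
Reactants: 8 [(1R,2R,5R)-5-(3-chloroprop-1-en-2-yl)-2-hydroxy-2-methylcyclopentyl]methyl 4-methylbenzenesulfonate; 9 dimethyl malonate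
Product: 11 dimethyl (3R,3aS,7aR)-3-hydroxy-3-methyl-7-methylideneoctahydro-1H-indene-5,5-dicarboxylate, via monoalkylated malonate 10 (not isolated)
Conditions: Cs2CO3 (2.5 equiv), NaI (cat.), DMF, high dilution, rt to 60 °C
Reagents that add atoms: none
Why: Double malonate alkylation, first at the allylic chloride and then by 6-exo-tet displacement of the primary tosylate, closes the cyclohexane as a trans-fused hydrindane because the two arms are trans on the cyclopentane; no stereocentre is formed.

Step 8
Reactants: 11 dimethyl (3R,3aS,7aR)-3-hydroxy-3-methyl-7-methylideneoctahydro-1H-indene-5,5-dicarboxylate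
Product: 12 dimethyl (3R,3aS,7R,7aR)-3,7-dihydroxy-3,7-dimethyloctahydro-1H-indene-5,5-dicarboxylate
Conditions: Co(acac)2 (cat.), PhSiH3, O2 (1 atm), THF, rt
Reagents that add atoms: dioxygen, O=O
Why: Mukaiyama hydration: hydrogen-atom transfer to the methylidene carbon gives the tertiary C7 radical, which should capture O2 on the equatorial face because the axial face is blocked by the 1,3-diaxial C5 ester (as at C8 of drimane-type exocyclic alkenes shielded by the angular methyl), giving equatorial hydroxyl and axial methyl.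

Step 9
Reactants: 12 dimethyl (3R,3aS,7R,7aR)-3,7-dihydroxy-3,7-dimethyloctahydro-1H-indene-5,5-dicarboxylate; 13 6-methylheptane-2,4-dione
Product: 16 (1S,3'R,3a'S,7'R,7a'R)-3',4,7'-trihydroxy-3',7'-dimethyl-3-(3-methylbutanoyl)-1',2',3',3a',4',6',7',7a'-octahydrospiro[cyclohex-3-ene-1,5'-indene]-2,6-dione, via dilithium dienolate 14 (not isolated), via triketo ester 15 (not isolated)
Conditions: 13 (4.5 equiv), LiN(iPr)2 (9 equiv), THF, −78 to 0 °C; then 12, 0 °C to rt, then reflux; aq. HCl
Reagents that add atoms: none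
Why: Dienolate 14 attacks an ester of 12 through its terminal carbon (crossed Claisen acylation of a 1,3-diketone dianion) to give 15 as its dianion, whose side-chain C4, the carbon between the 3- and 5-carbonyls, then adds to the second ester and expels methoxide, forming the C2–C3 bond of ring A. The closest known reaction type is the Claisen (Dieckmann-type) cyclisation of 3,5,7-triketo esters to 2-acylcyclohexane-1,3,5-triones, here run in one flask with the preceding acylation. Ring A closes in a 6-exo-trig mode onto the ester carbonyl; closure through side-chain C2 would need a four-membered ring and is excluded. The only new stereocentre is the spiro carbon, controlled by the locked chair of the trans-hydrindane: the axial ester is syn-diaxial to the C7 methyl and H-3a, so the intermolecular acylation should take the open equatorial ester and the intramolecular closure then falls on the axial one, which puts C2 axial and C6 equatorial as in the target. The step needs this ester discrimination and C- over O-acylation in the closure; the latter is secured because an enol lactone would be reopened by the methoxide set free, whereas the enolate of triketone 16 is the thermodynamic sink. The two tertiary hydroxyls are carried as lithium alkoxides (hence the excess of 14) and cannot lactonise in the trans-fused chair.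

Step 10
Reactants: 16 (1S,3'R,3a'S,7'R,7a'R)-3',4,7'-trihydroxy-3',7'-dimethyl-3-(3-methylbutanoyl)-1',2',3',3a',4',6',7',7a'-octahydrospiro[cyclohex-3-ene-1,5'-indene]-2,6-dione; 17 1-bromo-3-methylbut-2-ene (prenyl bromide)
Product: 18 (1S,3'R,3a'S,7'R,7a'R)-3',4,7'-trihydroxy-3',7'-dimethyl-3-(3-methylbutanoyl)-5,5-bis(3-methylbut-2-en-1-yl)-1',2',3',3a',4',6',7',7a'-octahydrospiro[cyclohex-3-ene-1,5'-indene]-2,6-dione
Conditions: 17 (2.3 equiv), NaOMe (3 equiv), MeOH, 0 °C to rt; aq. HCl
Reagents that add atoms: none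
Why: The dianion of the enolised triketone should be C-allylated twice at C5, its most basic carbon and the only CH position of ring A (gem-C-prenylation as known for acylphloroglucinols and filicinic acids in protic alkoxide media, which disfavour O-alkylation), without touching any stereocentre.

**Compound list**

1 | (+)-limonene 1,2-oxide, (4R)-1-methyl-4-(prop-1-en-2-yl)-7-oxabicyclo[4.1.0]heptane (cis/trans mixture) | C=C(C)[C@@H]1CCC2(C)OC2C1 | starting material
2 | (3R)-6-oxo-3-(prop-1-en-2-yl)heptanal | O=CC[C@@H](CCC(C)=O)C(C)=C | intermediate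
3 | (5S)-2-methyl-5-(prop-1-en-2-yl)cyclopent-1-ene-1-carbaldehyde | O=CC1=C(C)CC[C@H]1C(C)=C | intermediate
4 | (1S,2S,5R)-5-methyl-2-(prop-1-en-2-yl)-6-oxabicyclo[3.1.0]hexane-1-carbaldehyde (epoxide anti to isopropenyl) | O=C[C@@]12O[C@]1(C)CC[C@H]2C(C)=C | intermediate
5 | (1S,2R,5R)-2-hydroxy-2-methyl-5-(prop-1-en-2-yl)cyclopentane-1-carbaldehyde (not isolated) | O=C[C@H]1[C@@H](CC[C@@]1(C)O)C(C)=C | intermediate
6 | (1R,2R,3R)-2-(hydroxymethyl)-1-methyl-3-(prop-1-en-2-yl)cyclopentan-1-ol | OC[C@H]1[C@@H](CC[C@@]1(C)O)C(C)=C | intermediate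
7 | [(1R,2R,5R)-2-hydroxy-2-methyl-5-(prop-1-en-2-yl)cyclopentyl]methyl 4-methylbenzenesulfonate | Cc1ccc(cc1)S(=O)(=O)OC[C@H]1[C@@H](CC[C@@]1(C)O)C(C)=C | intermediate
8 | [(1R,2R,5R)-5-(3-chloroprop-1-en-2-yl)-2-hydroxy-2-methylcyclopentyl]methyl 4-methylbenzenesulfonate | Cc1ccc(cc1)S(=O)(=O)OC[C@H]1[C@@H](CC[C@@]1(C)O)C(=C)CCl | intermediate
9 | dimethyl malonate | COC(=O)CC(=O)OC | starting material
10 | dimethyl 2-{2-[(1R,2R,3R)-3-hydroxy-3-methyl-2-(tosyloxymethyl)cyclopentyl]prop-2-en-1-yl}propanedioate (not isolated) | Cc1ccc(cc1)S(=O)(=O)OC[C@H]1[C@@H](CC[C@@]1(C)O)C(=C)CC(C(=O)OC)C(=O)OC | intermediate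
11 | dimethyl (3R,3aS,7aR)-3-hydroxy-3-methyl-7-methylideneoctahydro-1H-indene-5,5-dicarboxylate (trans ring fusion) | COC(=O)C1(C(=O)OC)C[C@H]2[C@@H](CC[C@@]2(C)O)C(=C)C1 | intermediate
12 | dimethyl (3R,3aS,7R,7aR)-3,7-dihydroxy-3,7-dimethyloctahydro-1H-indene-5,5-dicarboxylate | COC(=O)C1(C(=O)OC)C[C@H]2[C@@H](CC[C@@]2(C)O)[C@](C)(O)C1 | intermediate
13 | 6-methylheptane-2,4-dione | CC(C)CC(=O)CC(C)=O | starting material
14 | dilithium 6-methylhepta-1,3-diene-2,4-diolate, dianion of 13 (not isolated) | [Li+].[Li+].C=C([O-])C=C([O-])CC(C)C | intermediate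
15 | methyl (3R,3aS,5S,7R,7aR)-3,7-dihydroxy-3,7-dimethyl-5-(7-methyl-3,5-dioxooctanoyl)octahydro-1H-indene-5-carboxylate (not isolated) | COC(=O)[C@@]1(C(=O)CC(=O)CC(=O)CC(C)C)C[C@H]2[C@@H](CC[C@@]2(C)O)[C@](C)(O)C1 | intermediate
16 | (1S,3'R,3a'S,7'R,7a'R)-3',4,7'-trihydroxy-3',7'-dimethyl-3-(3-methylbutanoyl)-1',2',3',3a',4',6',7',7a'-octahydrospiro[cyclohex-3-ene-1,5'-indene]-2,6-dione | C1C(=O)[C@@]2(C[C@H]3[C@@H](CC[C@@]3(C)O)[C@](C)(O)C2)C(=O)C(C(=O)CC(C)C)=C1O | intermediate
17 | 1-bromo-3-methylbut-2-ene (prenyl bromide) | CC(C)=CCBr | starting material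
18 | (1S,3'R,3a'S,7'R,7a'R)-3',4,7'-trihydroxy-3',7'-dimethyl-3-(3-methylbutanoyl)-5,5-bis(3-methylbut-2-en-1-yl)-1',2',3',3a',4',6',7',7a'-octahydrospiro[cyclohex-3-ene-1,5'-indene]-2,6-dione (CNP0198642.3) | CC(C)=CCC1(CC=C(C)C)C(=O)[C@@]2(C[C@H]3[C@@H](CC[C@@]3(C)O)[C@](C)(O)C2)C(=O)C(C(=O)CC(C)C)=C1O | target

**Totals.** Total step count: 10. Longest linear sequence: 10 steps (1 to 18); 9, 13 and 17 are commercial and enter directly.

**Steps most likely to fail**

1. Step 9. The intermolecular acylation may not discriminate well enough between the two diastereotopic esters, which would erode the spiro configuration. The closure may also stall on the hindered axial ester or at the O-acyl stage. Fallback from 12, returning at 16: the equatorial ester of 12 is saponified selectively with LiOH in THF/MeOH/H2O (the syn-diaxially shielded axial ester hydrolyses far more slowly) to the mono-acid (3R,3aS,5S,7R,7aR)-3,7-dihydroxy-5-(methoxycarbonyl)-3,7-dimethyloctahydro-1H-indene-5-carboxylic acid F1. Activation with 1,1'-carbonyldiimidazole in THF gives the acyl imidazolide F2. This is added to dienolate 14 at −78 °C to give 15, now isolated, and NaOMe in MeOH at reflux closes ring A and rejoins the route at 16. The ester differentiation is thereby made chemically before any C–C bond is formed, and the closure is run as a separate thermodynamic step.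

2. Step 4. The aldehyde may undergo pinacol coupling or over-reduction under SmI2, and the β-hydroxy aldehyde may dehydrate or open by retro-aldol during the equilibration at C1. Fallback from 4, returning at 6: Pinnick oxidation of 4 (NaClO2, NaH2PO4, 2-methylbut-2-ene, t-BuOH/H2O) gives the epoxy acid F3. Methylation (MeI, K2CO3, DMF) gives the methyl epoxy ester F4. Reductive opening of the α,β-epoxy ester with Na[PhSeB(OEt)3] in EtOH/AcOH gives the β-hydroxy ester F5, which tolerates NaOMe equilibration to the all-trans isomer. LiAlH4 in THF then reduces it to 6. The fragile aldehyde stage is avoided by working at the ester oxidation level.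

3. Step 8. Oxygen capture by the planar tertiary radical may show poor facial selectivity. Fallback from 11, returning at 12: mCPBA (NaHCO3, CH2Cl2, 0 °C) should epoxidise the methylidene group in a concerted manner from the open equatorial face to give the spiro-epoxide F6. LiI/AcOH in THF opens it at the methylene carbon to the iodohydrin F7. Bu3SnH/AIBN in toluene at 80 °C removes the iodine and gives 12.

**Further compounds**

F1 | step 9 | (3R,3aS,5S,7R,7aR)-3,7-dihydroxy-5-(methoxycarbonyl)-3,7-dimethyloctahydro-1H-indene-5-carboxylic acid | COC(=O)[C@@]1(C(=O)O)C[C@H]2[C@@H](CC[C@@]2(C)O)[C@](C)(O)C1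
F2 | step 9 | methyl (3R,3aS,5S,7R,7aR)-3,7-dihydroxy-5-(1H-imidazole-1-carbonyl)-3,7-dimethyloctahydro-1H-indene-5-carboxylate | COC(=O)[C@@]1(C(=O)n2ccnc2)C[C@H]3[C@@H](CC[C@@]3(C)O)[C@](C)(O)C1
F3 | step 4 | (1S,2S,5R)-5-methyl-2-(prop-1-en-2-yl)-6-oxabicyclo[3.1.0]hexane-1-carboxylic acid | OC(=O)[C@@]12O[C@]1(C)CC[C@H]2C(C)=C
F4 | step 4 | methyl (1S,2S,5R)-5-methyl-2-(prop-1-en-2-yl)-6-oxabicyclo[3.1.0]hexane-1-carboxylate | COC(=O)[C@@]12O[C@]1(C)CC[C@H]2C(C)=C
F5 | step 4 | methyl (1S,2R,5R)-2-hydroxy-2-methyl-5-(prop-1-en-2-yl)cyclopentane-1-carboxylate | COC(=O)[C@H]1[C@@H](CC[C@@]1(C)O)C(C)=C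
F6 | step 8 | dimethyl (3R,3aS,7R,7aR)-3-hydroxy-3-methyloctahydrospiro[indene-7,2'-oxirane]-5,5-dicarboxylate (oxirane oxygen equatorial) | COC(=O)C1(C(=O)OC)C[C@H]2[C@@H](CC[C@@]2(C)O)[C@@]3(CO3)C1
F7 | step 8 | dimethyl (3R,3aS,7R,7aR)-3,7-dihydroxy-7-(iodomethyl)-3-methyloctahydro-1H-indene-5,5-dicarboxylate | COC(=O)C1(C(=O)OC)C[C@H]2[C@@H](CC[C@@]2(C)O)[C@](CI)(O)C1
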